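**Assumption:** natural (+)-(3S,6E)-nerolidol (cabreuva-oil isolate, high ee) is taken as the cheap commercial chiral starting material; both halves of the target are made from it.

## Retrosynthetic overview

1. The only ring (14-membered) is closed last, at C13–C14, by intramolecular alkylation of a C14 sulfonyl carbanion with a C13 allylic chloride, followed by desulfonylation.
2. The seco-chain comes from the key step, an Ireland–Claisen [3,3] rearrangement of a tertiary allylic β-hydroxy ester. It forms C1–C2, the 3E olefin and the C1 stereocentre.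
3. The ester is assembled from two molecules of (S)-nerolidol: a β-lactone (carbinol, side chain, C1, C14) and 12-silyloxynerolidol (C2–C13).
4. The carbinol stereocentre is bought; C1 is set by 1,3-chirality transfer from the carbinol C–O of the second nerolidol unit.

(Ring numbering: C1 = ring CH, C2–C13 as in the target name, C14 = ring CH2 next to C1.)

## Route

**Step 1**
Reactants: 1, (+)-(3S,6E)-nerolidol
Product: 2, (3S,6E)-3,7,11-trimethyldodeca-6,10-diene-1,3-diol
Conditions: 9-BBN (2.2 equiv), THF, 0 °C → rt; then NaOH, H2O2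
Reagents that add atoms: hydrogen peroxide, OO (hydroxyl oxygen)
Why: Anti-Markovnikov hydroboration–oxidation; 9-BBN attacks only the monosubstituted vinyl group, and the stereocentre is untouched.

**Step 2**
Reactants: 2
Product: 3, (3S,6E)-3-hydroxy-3,7,11-trimethyldodeca-6,10-dienoic acid
Conditions: TEMPO (cat.), PhI(OAc)2, MeCN/H2O, rt
Reagents that add atoms: water, O
Why: TEMPO/BAIB oxidation takes only the primary alcohol to the acid (via the aldehyde hydrate); the tertiary OH and trisubstituted olefins are inert.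

**Step 3**
Reactants: 3
Product: 4, (4S)-4-[(3E)-4,8-dimethylnona-3,7-dien-1-yl]-4-methyloxetan-2-one
Conditions: PhSO2Cl, pyridine, 0 °C
Reagents that add atoms: none
Why: Adam β-lactonization by carboxyl activation; the carbinol C–O bond is not broken, so configuration is retained, and the strained lactone is an activated acyl donor.

**Step 4**
Reactants: 1
Product: 5, (3S,6E,10E)-3,7,11-trimethyldodeca-1,6,10-triene-3,12-diol (12-hydroxynerolidol)
Conditions: SeO2 (cat.), t-BuOOH, salicylic acid (cat.), CH2Cl2, 0 °C → rt; then NaBH4, MeOH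
Reagents that add atoms: selenium dioxide, O=[Se]=O, with tert-butyl hydroperoxide, CC(C)(C)OO (oxygen source)
Why: Selenium dioxide allylic oxidation (ene reaction then [2,3] shift) hydroxylates the terminal (E)-methyl selectively, giving the (E)-allylic alcohol.

**Step 5**
Reactants: 5
Product: 6, (3S,6E,10E)-12-(tert-butyldimethylsilyloxy)-3,7,11-trimethyldodeca-1,6,10-trien-3-ol
Conditions: TBSCl, imidazole, CH2Cl2, 0 °C
Reagents that add atoms: TBSCl, CC(C)(C)[Si](C)(C)Cl
Why: Silylation of the primary allylic OH is far faster than of the hindered tertiary OH.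

**Step 6**
Reactants: 6 (1.3 equiv) and 4
Product: 7, (3S,6E,10E)-12-(TBSO)-3,7,11-trimethyldodeca-1,6,10-trien-3-yl (3S,6E)-3-hydroxy-3,7,11-trimethyldodeca-6,10-dienoate
Conditions: n-BuLi (1 equiv to 6), THF, −78 °C; slow addition of 4; −78 → −20 °C; aq. NH4Cl
Reagents that add atoms: none
Why: Acyl–oxygen opening of the β-lactone by the tertiary lithium alkoxide (alkoxide acylation) gives the tertiary allylic ester and frees the carbinol OH; neither stereocentre is involved.

**Step 7 (key step)**
Reactants: 7
Product: 8, (2R,3S,6E)-2-[(2E,6E,10E)-12-(TBSO)-3,7,11-trimethyldodeca-2,6,10-trien-1-yl]-3-hydroxy-3,7,11-trimethyldodeca-6,10-dienoic acid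
Conditions: LDA (2.3 equiv), THF, −78 °C; TMSCl/Et3N, −78 → 23 °C; K2CO3, MeOH/H2O; AgNO3–silica chromatography
Reagents that add atoms: none
Why: Dianionic Ireland–Claisen [3,3] rearrangement: the chelated Z(O)-enolate reacts through a chair with the methyl of the tertiary allylic carbon axial, so the C–O stereocentre of the second nerolidol unit is transferred suprafacially to C1 (1R) and the new C3=C4 olefin is E; the minor Z isomer, which is also the C1 epimer, is removed.

**Step 8**
Reactants: 8
Product: 9, (2S,3S,6E)-2-[(2E,6E,10E)-12-(TBSO)-3,7,11-trimethyldodeca-2,6,10-trien-1-yl]-3,7,11-trimethyldodeca-6,10-diene-1,3-diol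
Conditions: LiAlH4, THF, 0 °C → rt
Reagents that add atoms: none
Why: Hydride reduction of the carboxylic acid to the primary alcohol (C14); the TBS ether and olefins survive, and C1 cannot epimerize afterwards.

**Step 9**
Reactants: 9
Product: 10, the C14 phenyl sulfide (primary OH of 9 replaced by SPh; C1 R, carbinol S)
Conditions: PhSSPh, n-Bu3P, pyridine, rt
Reagents that add atoms: diphenyl disulfide, c1ccccc1SSc1ccccc1
Why: Hata sulfenylation (SN2 on the alkoxyphosphonium) converts only the primary alcohol; the tertiary OH and silyl ether are untouched.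

**Step 10**
Reactants: 10
Product: 11, the C14 phenyl sulfone
Conditions: (NH4)6Mo7O24·4H2O (cat.), 30% H2O2, EtOH, 0 °C → rt
Reagents that add atoms: hydrogen peroxide, OO
Why: Mo(VI)-catalysed sulfide-to-sulfone oxidation is chemoselective for sulfur over trisubstituted olefins.

**Step 11**
Reactants: 11
Product: 12, the C13 primary allylic alcohol (TBS removed)
Conditions: TBAF, THF, 0 °C
Reagents that add atoms: none
Why: Fluoride-induced desilylation; the sulfone and tertiary alcohol are inert.

**Step 12**
Reactants: 12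
Product: 13, the C13 allylic chloride
Conditions: NCS, Me2S, CH2Cl2, −20 → 0 °C
Reagents that add atoms: N-chlorosuccinimide, O=C1CCC(=O)N1Cl
Why: Corey–Kim chlorination converts the primary allylic alcohol to the chloride by SN2, without allylic transposition or E/Z loss, and leaves the tertiary OH alone.

**Step 13 (ring closure)**
Reactants: 13
Product: 14, (1R)-1-[(2S,5E)-2-hydroxy-6,10-dimethylundeca-5,9-dien-2-yl]-14-(phenylsulfonyl)-4,8,12-trimethylcyclotetradeca-3,7,11-triene (3E,7E,11E; C14 epimers)
Conditions: LiHMDS (2.2 equiv), THF, 2 mM (syringe-pump addition), −78 → 0 °C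
Reagents that add atoms: none
Why: Intramolecular SN2 alkylation of the α-sulfonyl carbanion by the unhindered primary allylic chloride under high dilution closes the 14-membered ring at C13–C14; the C14 configuration is irrelevant.

**Step 14**
Reactants: 14
Product: 15, colleterpenol, (2S,5E)-6,10-dimethyl-2-[(1R,3E,7E,11E)-4,8,12-trimethylcyclotetradeca-3,7,11-trien-1-yl]undeca-5,9-dien-2-ol
Conditions: Na(Hg) 6%, Na2HPO4, MeOH/THF, −20 °C
Reagents that add atoms: none
Why: Reductive desulfonylation (single-electron transfer) replaces C–S by C–H; the sulfone is not allylic, so no olefin migration occurs and both stereocentres are untouched.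

## Compound list

1 | (+)-(3S,6E)-nerolidol | CC(C)=CCC/C(C)=C/CC[C@](C)(O)C=C | starting material
2 | (3S,6E)-3,7,11-trimethyldodeca-6,10-diene-1,3-diol | CC(C)=CCC/C(C)=C/CC[C@](C)(O)CCO | intermediate
3 | (3S,6E)-3-hydroxy-3,7,11-trimethyldodeca-6,10-dienoic acid | CC(C)=CCC/C(C)=C/CC[C@](C)(O)CC(=O)O | intermediate
4 | (4S)-4-[(3E)-4,8-dimethylnona-3,7-dienyl]-4-methyloxetan-2-one | CC(C)=CCC/C(C)=C/CC[C@]1(C)OC(=O)C1 | intermediate
5 | (3S,6E,10E)-3,7,11-trimethyldodeca-1,6,10-triene-3,12-diol | OC/C(C)=C/CC/C(C)=C/CC[C@](C)(O)C=C | intermediate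
6 | 12-O-TBS ether of 5 | CC(C)(C)[Si](C)(C)OC/C(C)=C/CC/C(C)=C/CC[C@](C)(O)C=C | intermediate
7 | tertiary allylic β-hydroxy ester from 4 and 6 | CC(C)=CCC/C(C)=C/CC[C@](C)(O)CC(=O)O[C@](C)(C=C)CC/C=C(\C)CC/C=C(\C)CO[Si](C)(C)C(C)(C)C | intermediate
8 | (2R,3S)-Claisen acid, 3E | CC(C)=CCC/C(C)=C/CC[C@](C)(O)[C@H](C(=O)O)C/C=C(\C)CC/C=C(\C)CC/C=C(\C)CO[Si](C)(C)C(C)(C)C | intermediate
9 | (2S,3S)-1,3-diol | CC(C)=CCC/C(C)=C/CC[C@](C)(O)[C@H](CO)C/C=C(\C)CC/C=C(\C)CC/C=C(\C)CO[Si](C)(C)C(C)(C)C | intermediate
10 | C14 phenyl sulfide | CC(C)=CCC/C(C)=C/CC[C@](C)(O)[C@H](CSc1ccccc1)C/C=C(\C)CC/C=C(\C)CC/C=C(\C)CO[Si](C)(C)C(C)(C)C | intermediate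
11 | C14 phenyl sulfone | CC(C)=CCC/C(C)=C/CC[C@](C)(O)[C@H](CS(=O)(=O)c1ccccc1)C/C=C(\C)CC/C=C(\C)CC/C=C(\C)CO[Si](C)(C)C(C)(C)C | intermediate
12 | sulfone allylic alcohol | CC(C)=CCC/C(C)=C/CC[C@](C)(O)[C@H](CS(=O)(=O)c1ccccc1)C/C=C(\C)CC/C=C(\C)CC/C=C(\C)CO | intermediate
13 | sulfone allylic chloride | CC(C)=CCC/C(C)=C/CC[C@](C)(O)[C@H](CS(=O)(=O)c1ccccc1)C/C=C(\C)CC/C=C(\C)CC/C=C(\C)CCl | intermediate
14 | macrocyclic C14 sulfone (C14 epimers) | CC(C)=CCC/C(C)=C/CC[C@](C)(O)[C@H]1C/C=C(\C)CC/C=C(\C)CC/C=C(\C)CC1S(=O)(=O)c2ccccc2 | intermediate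
15 | colleterpenol | CC(C)=CCC/C(C)=C/CC[C@](C)(O)[C@H]1C/C=C(\C)CC/C=C(\C)CC/C=C(\C)CC1 | target

## Totals and risks

Total steps: 14. Longest linear sequence: 12 (1 → 2 → 3 → 4 → 7 → 8 → 9 → 10 → 11 → 12 → 13 → 14 → 15; steps 4 and 5 are the short convergent branch).

Steps most likely to fail:

1. **Step 7 (Ireland–Claisen).** The methyl and CH2 groups on the tertiary allylic carbon differ little in size, so the E:Z ratio at C3=C4 may be only about 2–3:1. Every Z product is also the C1 epimer, so the loss is in yield and separation, not in the purity of the E material. Fallback: C-alkylate the chelated dianion of the methyl ester of 3 with (2E,6E,10E)-12-(TBSO)farnesyl bromide (from farnesol), so the 3E geometry is bought in the olefin; the rest of the route is unchanged.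
2. **Step 6 (lactone opening by a tertiary alkoxide).** Enolization of the β-lactone or oligomerization by the product alkoxide can compete. Fallback: protect the carbinol of 3 as its TES ether, make the acid chloride (Ghosez reagent), acylate the lithium alkoxide of 6, and remove the TES group before step 7.
3. **Step 13 (macrocyclization).** Oligomerization or O-alkylation can compete with 14-ring closure. Fallback: reverse the polarity, with an allylic sulfone at C13 (13 analogue + PhSO2Na) and a C14 iodide with the carbinol silylated; close by Biellmann-type alkylation and remove the allylic sulfone with PdCl2(dppp)/LiBHEt3.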